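The cyclohexene ring is opened at the C4–C5 bond, the two carbinol carbons of the cis-diol that lies anti to both allylic oxygens (O3, O6). An SmI2 pinacol cyclisation of a (Z)-2,5-bis(silyloxy)hex-3-enedial closes this bond and sets C4 and C5 in one operation. The dialdehyde, its Z-alkene and the C6 stereocentre are cut from levoglucosenone (sugar carbons s1–s6 become ring C4, C3, C2, C1, C6, C5). The benzoyloxymethyl group enters at the enone β-carbon by radical addition, and an orthoester opening finally places the second benzoate on the axial O5.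

Key step: step 9

Remark on numbering: ring carbon C1 carries the exocyclic C7H2OBz, C2 is the vinylic CH, and C3–C6 follow round the ring; O3–O7 are the oxygens on these carbons. The locants s1–s6 are the sugar positions of levoglucosenone (s1 acetal carbon, s2 carbonyl, s3=s4 alkene, s5, s6). Levoglucosenone and chloromethyl benzoate are taken as commercial.

Step 1
Reactants: 1 chloromethyl benzoate
Product: 2 iodomethyl benzoate
Conditions: NaI, acetone, rt, dark
Reagents that add atoms: sodium iodide, [Na+].[I-]
Why: Finkelstein halide exchange, driven by precipitation of NaCl, should give the iodide needed as radical precursor.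

Step 2
Reactants: 3 levoglucosenone, (1S,5R)-6,8-dioxabicyclo[3.2.1]oct-2-en-4-one; 2 iodomethyl benzoate
Product: 4 [(1S,2R,5R)-4-oxo-6,8-dioxabicyclo[3.2.1]octan-2-yl]methyl benzoate
Conditions: (Me3Si)3SiH, AIBN (cat.), toluene, 80 °C, slow addition of the silane
Reagents that add atoms: none
Why: In this Giese reaction the nucleophilic benzoyloxymethyl radical should add to the enone β-carbon (s4) from the face opposite the 1,6-anhydro bridge and the α-keto radical then takes hydrogen from the silane, the new stereocentre being erased again in step 3.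

Step 3
Reactants: 4 [(1S,2R,5R)-4-oxo-6,8-dioxabicyclo[3.2.1]octan-2-yl]methyl benzoate
Product: 5 [(1S,5R)-4-oxo-6,8-dioxabicyclo[3.2.1]oct-2-en-2-yl]methyl benzoate
Conditions: IBX, DMSO, 70 °C
Reagents that add atoms: none
Why: IBX-mediated α,β-dehydrogenation of a ketone should restore the enone, since only the s3 methylene can enolise (the other α-carbon is the bridgehead acetal carbon) and the double bond therefore returns between s3 and the now substituted s4.

Step 4
Reactants: 5 [(1S,5R)-4-oxo-6,8-dioxabicyclo[3.2.1]oct-2-en-2-yl]methyl benzoate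
Product: 6 [(1S,4S,5R)-4-hydroxy-6,8-dioxabicyclo[3.2.1]oct-2-en-2-yl]methyl benzoate (D-threo alcohol)
Conditions: NaBH4, CeCl3·7H2O, MeOH, −40 °C
Reagents that add atoms: none
Why: Luche 1,2-reduction should deliver hydride to the face away from the anhydro bridge and so give the (4S)-alcohol, whose carbinol configuration is corrected in step 5.

Step 5
Reactants: 6 [(1S,4S,5R)-4-hydroxy-6,8-dioxabicyclo[3.2.1]oct-2-en-2-yl]methyl benzoate
Product: 8 [(1S,4R,5R)-4-hydroxy-6,8-dioxabicyclo[3.2.1]oct-2-en-2-yl]methyl benzoate (D-erythro alcohol), via erythro formate 7 (not isolated)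
Conditions: PPh3, DIAD, HCO2H, THF, 0 °C to rt; then KHCO3, MeOH, rt
Reagents that add atoms: formic acid, O=CO
Why: In this Mitsunobu reaction formate should displace the allylic oxyphosphonium by SN2 from the open face, inverting s2 to (4R), the configuration of ring C3, and the labile formate is methanolysed in the same flask while the benzoate stays.

Step 6
Reactants: 8 [(1S,4R,5R)-4-hydroxy-6,8-dioxabicyclo[3.2.1]oct-2-en-2-yl]methyl benzoate
Product: 10 [(2S,3Z,5R)-1,2,5,6-tetrahydroxyhex-3-en-3-yl]methyl benzoate, via lactol 9 (not isolated)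
Conditions: Amberlyst-15 (H+ form), THF/H2O, 50 °C; filter; then NaBH4, 0 °C
Reagents that add atoms: water, O
Why: Acid hydrolysis of the strained 1,6-anhydro acetal (fast for a 3,4-dideoxy sugar) should free the pyranose, which NaBH4 reduces through its open-chain aldehyde to the alditol, so that no stereocentre is touched and the Z-alkene is simply the former ring alkene.

Step 7
Reactants: 10 [(2S,3Z,5R)-1,2,5,6-tetrahydroxyhex-3-en-3-yl]methyl benzoate
Product: 11 [(2S,3Z,5R)-1,2,5,6-tetrakis(triethylsilyloxy)hex-3-en-3-yl]methyl benzoate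
Conditions: TESCl, imidazole, DMAP (cat.), DMF, 0 °C to rt
Reagents that add atoms: chlorotriethylsilane, CC[Si](Cl)(CC)CC
Why: Exhaustive silylation should cap all four hydroxyls in one operation, leaving two primary and two secondary TES ethers that the next step tells apart.

Step 8
Reactants: 11 [(2S,3Z,5R)-1,2,5,6-tetrakis(triethylsilyloxy)hex-3-en-3-yl]methyl benzoate
Product: 12 [(2S,3Z,5R)-1,6-dioxo-2,5-bis(triethylsilyloxy)hex-3-en-3-yl]methyl benzoate
Conditions: (COCl)2, DMSO, CH2Cl2, −78 to −30 °C; then Et3N, −78 to 0 °C; used crude at once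
Reagents that add atoms: none
Why: Swern oxidation applied directly to silyl ethers should convert only the two primary TES ethers (via alkoxysulfonium ions) into aldehydes while the secondary TES ethers remain, and the cold, brief contact with base protects the α-silyloxy β,γ-unsaturated aldehydes from enolisation.

Step 9
Reactants: 12 [(2S,3Z,5R)-1,6-dioxo-2,5-bis(triethylsilyloxy)hex-3-en-3-yl]methyl benzoate
Product: 13 [(3R,4R,5S,6S)-4,5-dihydroxy-3,6-bis(triethylsilyloxy)cyclohex-1-en-1-yl]methyl benzoate
Conditions: SmI2 (3 equiv), t-BuOH, THF (0.01 M), −78 to −20 °C; aq. NH4Cl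
Reagents that add atoms: none
Why: Two single-electron transfers from SmI2 convert the C4 and C5 aldehydes into samarium ketyls that couple to a trivalent samarium cis-diolate, which t-BuOH and the work-up protonate. The closest known reaction type is the SmI2-mediated intramolecular pinacol coupling of carbohydrate-derived 1,6-dialdehydes to cyclitols. The six-membered carbocycle closes in the 6-exo-trig mode (ketyl carbon onto the other carbonyl carbon), the Z-alkene C1=C2 holding the two termini close together. C4 and C5 should be set cis to each other because both ketyl oxygens bind samarium in the coupling transition state, and each new C–O bond should be set anti to the neighbouring silyloxy group (on C3 and on C6) by dipole and steric repulsion; because O3 and O6 lie on the same face, both preferences point to the single (4R,5S)-diol. The step needs ring closure to outrun intermolecular coupling and β-elimination of silanolate, which high dilution, low temperature and the absence of HMPA should secure, and the benzoate should be inert under these conditions.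

Step 10
Reactants: 13 [(3R,4R,5S,6S)-4,5-dihydroxy-3,6-bis(triethylsilyloxy)cyclohex-1-en-1-yl]methyl benzoate
Product: 16 [(3R,4S,5R,6S)-5-(benzoyloxy)-3,4,6-trihydroxycyclohex-1-en-1-yl]methyl benzoate, via cyclic 4,5-orthobenzoate 14 (not isolated), via 5-O-benzoate bis-silyl ether 15 (not isolated)
Conditions: PhC(OMe)3, CSA (cat.), CH2Cl2, rt; then AcOH/H2O/THF, rt
Reagents that add atoms: trimethyl orthobenzoate, COC(OC)(OC)c1ccccc1; water, O
Why: Acid-catalysed exchange should give the cis-fused cyclic orthoester, whose acid hydrolysis (regioselective orthoester opening) collapses to the axial ester, which is O5 because allylic 1,2-strain between C7 and the C6 silyloxy group holds O6 pseudoaxial and hence O5 axial, and the same aqueous acid then removes both TES ethers.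

Compound list
1 | chloromethyl benzoate | O=C(OCCl)c1ccccc1 | starting material
2 | iodomethyl benzoate | O=C(OCI)c1ccccc1 | intermediate
3 | levoglucosenone, (1S,5R)-6,8-dioxabicyclo[3.2.1]oct-2-en-4-one | O=C1C=C[C@H]2CO[C@@H]1O2 | starting material
4 | [(1S,2R,5R)-4-oxo-6,8-dioxabicyclo[3.2.1]octan-2-yl]methyl benzoate | O=C1C[C@H](COC(=O)c3ccccc3)[C@H]2CO[C@@H]1O2 | intermediate
5 | [(1S,5R)-4-oxo-6,8-dioxabicyclo[3.2.1]oct-2-en-2-yl]methyl benzoate | O=C1C=C(COC(=O)c3ccccc3)[C@H]2CO[C@@H]1O2 | intermediate
6 | [(1S,4S,5R)-4-hydroxy-6,8-dioxabicyclo[3.2.1]oct-2-en-2-yl]methyl benzoate (D-threo) | O[C@H]1C=C(COC(=O)c3ccccc3)[C@H]2CO[C@@H]1O2 | intermediate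
7 | [(1S,4R,5R)-4-(formyloxy)-6,8-dioxabicyclo[3.2.1]oct-2-en-2-yl]methyl benzoate (erythro formate, not isolated) | O=CO[C@@H]1C=C(COC(=O)c3ccccc3)[C@H]2CO[C@@H]1O2 | intermediate
8 | [(1S,4R,5R)-4-hydroxy-6,8-dioxabicyclo[3.2.1]oct-2-en-2-yl]methyl benzoate (D-erythro) | O[C@@H]1C=C(COC(=O)c3ccccc3)[C@H]2CO[C@@H]1O2 | intermediate
9 | 4-C-[(benzoyloxy)methyl]-3,4-dideoxy-D-erythro-hex-3-enopyranose (lactol, anomeric mixture, not isolated) | OC1O[C@H](CO)C(COC(=O)c2ccccc2)=C[C@H]1O | intermediate
10 | [(2S,3Z,5R)-1,2,5,6-tetrahydroxyhex-3-en-3-yl]methyl benzoate | OC[C@H](O)/C=C(/COC(=O)c1ccccc1)[C@H](O)CO | intermediate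
11 | [(2S,3Z,5R)-1,2,5,6-tetrakis(triethylsilyloxy)hex-3-en-3-yl]methyl benzoate | CC[Si](CC)(CC)OC[C@H](O[Si](CC)(CC)CC)/C=C(/COC(=O)c1ccccc1)[C@H](O[Si](CC)(CC)CC)CO[Si](CC)(CC)CC | intermediate
12 | [(2S,3Z,5R)-1,6-dioxo-2,5-bis(triethylsilyloxy)hex-3-en-3-yl]methyl benzoate | O=C[C@H](O[Si](CC)(CC)CC)/C=C(/COC(=O)c1ccccc1)[C@H](O[Si](CC)(CC)CC)C=O | intermediate
13 | [(3R,4R,5S,6S)-4,5-dihydroxy-3,6-bis(triethylsilyloxy)cyclohex-1-en-1-yl]methyl benzoate | O=C(OCC1=C[C@@H](O[Si](CC)(CC)CC)[C@H](O)[C@H](O)[C@H]1O[Si](CC)(CC)CC)c1ccccc1 | intermediate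
14 | cyclic methyl orthobenzoate of 13 (2-methoxy-2-phenyl-1,3-dioxolane cis-fused at C4/C5, orthoester carbon as a mixture, not isolated) | O=C(OCC1=C[C@@H](O[Si](CC)(CC)CC)[C@@H]2OC(OC)(c3ccccc3)O[C@@H]2[C@H]1O[Si](CC)(CC)CC)c1ccccc1 | intermediate
15 | [(3R,4R,5S,6S)-5-(benzoyloxy)-4-hydroxy-3,6-bis(triethylsilyloxy)cyclohex-1-en-1-yl]methyl benzoate (not isolated) | O=C(OCC1=C[C@@H](O[Si](CC)(CC)CC)[C@H](O)[C@H](OC(=O)c2ccccc2)[C@H]1O[Si](CC)(CC)CC)c1ccccc1 | intermediate
16 | [(3R,4S,5R,6S)-5-(benzoyloxy)-3,4,6-trihydroxycyclohex-1-en-1-yl]methyl benzoate (CNP0198957.1) | O=C(OCC1=C[C@@H](O)[C@H](O)[C@H](OC(=O)c2ccccc2)[C@H]1O)c1ccccc1 | target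

Total step count: 10. Longest linear sequence: 10 steps (steps 1–10, from chloromethyl benzoate 1 through iodide 2 to 16; levoglucosenone 3 joins this line at step 2).

Steps most likely to fail

Step 9. The two α-silyloxy β,γ-unsaturated aldehydes may isomerise into conjugation, the samarium ketyls may lose silanolate by β-elimination before the ring closes, or intermolecular coupling may compete. The fallback sets out from 12 and comes back at 13, closing the same C4–C5 connection by metathesis instead of reduction. Double Wittig methylenation of 12 (Ph3P=CH2, THF, −78 °C) would give [(3R,4Z,6S)-3,6-bis(triethylsilyloxy)octa-1,4,7-trien-4-yl]methyl benzoate F4. Ring-closing metathesis with the second-generation Grubbs catalyst (CH2Cl2, 40 °C) would join the two former aldehyde carbons as the C4=C5 double bond of [(3S,6R)-3,6-bis(triethylsilyloxy)cyclohexa-1,4-dien-1-yl]methyl benzoate F5. Dihydroxylation with OsO4 (cat.)/NMO should take the less substituted C4=C5 alkene (the C1=C2 alkene is trisubstituted and deactivated by the allylic benzoate) from the face anti to both silyloxy groups and return 13.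

Step 6. Under the acid the allylic C–O bonds may ionise (allylic transposition, dehydration towards furans), the anhydride may re-close so that the opening stays incomplete, and the benzoate may migrate during the NaBH4 stage. The fallback sets out from 8 and comes back at 12, replacing hydrolysis and reduction by an irreversible thioacetal opening. Propane-1,3-dithiol with BF3·OEt2 (CH2Cl2, −20 °C) would convert 8 into [(2S,3Z,5R)-5-(1,3-dithian-2-yl)-1,2,5-trihydroxypent-3-en-3-yl]methyl benzoate F1. TESOTf/2,6-lutidine would give [(2S,3Z,5R)-5-(1,3-dithian-2-yl)-1,2,5-tris(triethylsilyloxy)pent-3-en-3-yl]methyl benzoate F2. Swern oxidation of its single primary TES ether would give [(2S,3Z,5R)-5-(1,3-dithian-2-yl)-1-oxo-2,5-bis(triethylsilyloxy)pent-3-en-3-yl]methyl benzoate F3. Unmasking of the dithiane with MeI and CaCO3 in aqueous MeCN would deliver 12.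

Step 10. The hemi-orthoester may collapse through the other half-chair, in which O5 is equatorial, and so deliver the ester to O4. The fallback sets out from 13 and comes back at 15, using the complementary equatorial-selective acylation. Bu2SnO (toluene, reflux, water removal) would give the 4,5-O-dibutylstannylene acetal of 13 F6. BzCl at 0 °C should then acylate the equatorial oxygen of the stannylene to give 15, which the acid desilylation of step 10 converts into 16.

Further compounds
F1 | step 6 | [(2S,3Z,5R)-5-(1,3-dithian-2-yl)-1,2,5-trihydroxypent-3-en-3-yl]methyl benzoate | S1CCCSC1[C@H](O)/C=C(/COC(=O)c2ccccc2)[C@H](O)CO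
F2 | step 6 | [(2S,3Z,5R)-5-(1,3-dithian-2-yl)-1,2,5-tris(triethylsilyloxy)pent-3-en-3-yl]methyl benzoate | S1CCCSC1[C@H](O[Si](CC)(CC)CC)/C=C(/COC(=O)c2ccccc2)[C@H](O[Si](CC)(CC)CC)CO[Si](CC)(CC)CC
F3 | step 6 | [(2S,3Z,5R)-5-(1,3-dithian-2-yl)-1-oxo-2,5-bis(triethylsilyloxy)pent-3-en-3-yl]methyl benzoate | S1CCCSC1[C@H](O[Si](CC)(CC)CC)/C=C(/COC(=O)c2ccccc2)[C@H](O[Si](CC)(CC)CC)C=O
F4 | step 9 | [(3R,4Z,6S)-3,6-bis(triethylsilyloxy)octa-1,4,7-trien-4-yl]methyl benzoate | C=C[C@H](O[Si](CC)(CC)CC)/C=C(/COC(=O)c1ccccc1)[C@H](O[Si](CC)(CC)CC)C=C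
F5 | step 9 | [(3S,6R)-3,6-bis(triethylsilyloxy)cyclohexa-1,4-dien-1-yl]methyl benzoate | O=C(OCC1=C[C@@H](O[Si](CC)(CC)CC)C=C[C@H]1O[Si](CC)(CC)CC)c1ccccc1
F6 | step 10 | 4,5-O-dibutylstannylene acetal of 13 | O=C(OCC1=C[C@@H](O[Si](CC)(CC)CC)[C@@H]2O[Sn](CCCC)(CCCC)O[C@@H]2[C@H]1O[Si](CC)(CC)CC)c1ccccc1
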